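**Plan**

- Kukoamine A is a symmetric spermine diamide. Each end is a 3-(3,4-dihydroxyphenyl)propanamide in which the ring carbon para to one hydroxyl (meta to the other) is bonded to the β-carbon of the acyl chain.
- Retrosynthesis: restore the two Cα=Cβ double bonds and the benzyl-type protection, then cut both aryl–Cβ bonds at once. This gives a Cbz-protected spermine bis-acrylamide and two molecules of 4-bromo-1,2-bis(benzyloxy)benzene. The two acrylamide C–N bonds are cut last, back to spermine.
- Forward: spermine is differentiated (primary N as trifluoroacetamide, secondary N as Cbz), unmasked and acryloylated. Both aryl rings are then attached in one two-directional Heck coupling, and a single hydrogenation saturates both alkenes and removes all six benzyl-type groups.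
- No ring is formed in the route (the two benzene rings are bought), and the target has no stereocentre. The E geometry of the Heck product is erased by the hydrogenation.

Key step: step 5

Assumption: the target is taken as the free base drawn. The last hydrogenation is run with acetic acid present, and the acetate salt is neutralised under argon during work-up.

**Step 1**
Reactants: 1 spermine; 2 ethyl trifluoroacetate; 3 N-(benzyloxycarbonyloxy)succinimide
Product: 5 N1,N12-bis(trifluoroacetyl)-N4,N9-bis(benzyloxycarbonyl)spermine, via N1,N12-bis(trifluoroacetyl)spermine 4 (not isolated)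
Conditions: CF3CO2Et (2.1 equiv), MeOH, −78 → 0 °C; then CbzOSu (2.3 equiv), Et3N, 0 °C → rt
Reagents that add atoms: ethyl trifluoroacetate, CCOC(=O)C(F)(F)F; N-(benzyloxycarbonyloxy)succinimide, O=C(OCc1ccccc1)ON1C(=O)CCC1=O
Why: Aminolysis of ethyl trifluoroacetate at low temperature is selective for the unhindered primary amines, and the two secondary amines left over are then captured as benzyl carbamates by the succinimidyl carbonate (chemoselective N-trifluoroacetylation followed by carbamate formation).

**Step 2**
Reactants: 5 N1,N12-bis(trifluoroacetyl)-N4,N9-bis(benzyloxycarbonyl)spermine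
Product: 6 N4,N9-bis(benzyloxycarbonyl)spermine
Conditions: K2CO3, MeOH–H2O, rt → 50 °C
Reagents that add atoms: none
Why: The strongly electrophilic trifluoroacetamides are cleaved by mild basic hydrolysis, conditions under which benzyl carbamates are inert.

**Step 3**
Reactants: 6 N4,N9-bis(benzyloxycarbonyl)spermine; 7 acryloyl chloride
Product: 8 dibenzyl butane-1,4-diylbis[(3-acrylamidopropyl)carbamate]
Conditions: CH2=CHCOCl (2.2 equiv), Et3N, CH2Cl2, −20 → 0 °C, BHT (trace)
Reagents that add atoms: acryloyl chloride, C=CC(=O)Cl
Why: N-acylation of the two primary amines by the acid chloride is much faster at low temperature than conjugate addition to the acrylamide being formed, and the internal nitrogens are blocked as carbamates (amide formation from an acyl chloride).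

**Step 4**
Reactants: 9 4-bromocatechol; 10 benzyl bromide
Product: 11 4-bromo-1,2-bis(benzyloxy)benzene
Conditions: BnBr (2.3 equiv), K2CO3, DMF, 60 °C
Reagents that add atoms: benzyl bromide, BrCc1ccccc1
Why: Both phenoxides formed with carbonate displace bromide from benzyl bromide in an SN2 reaction (Williamson ether synthesis), and the aryl bromide is untouched.

**Step 5**
Reactants: 8 dibenzyl butane-1,4-diylbis[(3-acrylamidopropyl)carbamate]; 11 4-bromo-1,2-bis(benzyloxy)benzene
Product: 12 N4,N9-bis(benzyloxycarbonyl)-N1,N12-bis[(E)-3,4-bis(benzyloxy)cinnamoyl]spermine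
Conditions: 11 (2.4 equiv), Pd(OAc)2 (5 mol %), P(o-tol)3 (12 mol %), Et3N, DMF, 100 °C, degassed, BHT (trace)
Reagents that add atoms: 4-bromo-1,2-bis(benzyloxy)benzene, Brc1ccc(OCc2ccccc2)c(OCc2ccccc2)c1
Why: Zerovalent palladium, formed in the flask from Pd(OAc)2 and P(o-tol)3, inserts into the C–Br bond of 11, the resulting arylpalladium bromide (divalent palladium) binds a terminal alkene of 8, syn migratory insertion delivers the aryl group to the unsubstituted CH2 terminus, and syn β-hydride elimination releases the E-cinnamamide while Et3N takes up HBr and returns the catalyst to the zerovalent state, after which the cycle repeats at the second, remote acrylamide. The closest known reaction type is the Mizoroki–Heck arylation of acrylamides and acrylates with electron-rich aryl bromides under phosphine-assisted conditions. No ring is closed and no stereocentre is created; the only stereochemical outcome is the E geometry of the new alkenes, which is favoured in the elimination and is removed in any case by the later hydrogenation. The step needs arylation at the terminal (β) carbon and only once per alkene: the polarisation of the acrylamide and the unsubstituted CH2 terminus direct the aryl group there, and the β-aryl acrylamide formed is far less reactive towards a second insertion. The point of attachment on the arene is fixed by the bromine of 11, para to one benzyloxy group and meta to the other, and the benzyl ethers keep the oxidation-prone catechol masked. The two internal nitrogens are carbamates, so no basic amine is present to bind palladium or to add to the acrylamide.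

**Step 6**
Reactants: 12 N4,N9-bis(benzyloxycarbonyl)-N1,N12-bis[(E)-3,4-bis(benzyloxy)cinnamoyl]spermine
Product: 13 kukoamine A
Conditions: H2 (1–3 bar), 10% Pd/C, THF–MeOH–AcOH, rt; then basic ion-exchange resin, degassed MeOH, Ar
Reagents that add atoms: none
Why: Catalytic hydrogenation over palladium saturates both conjugated alkenes, and hydrogenolysis cleaves the four aryl benzyl ethers and the two benzyl carbamates (the carbamic acids then lose carbon dioxide), while acetic acid keeps the liberated amines protonated so that they do not poison the catalyst.

**Compound list**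

1 | spermine | NCCCNCCCCNCCCN | starting material
2 | ethyl trifluoroacetate | CCOC(=O)C(F)(F)F | starting material
3 | N-(benzyloxycarbonyloxy)succinimide | O=C(OCc1ccccc1)ON1C(=O)CCC1=O | starting material
4 | N1,N12-bis(trifluoroacetyl)spermine | O=C(NCCCNCCCCNCCCNC(=O)C(F)(F)F)C(F)(F)F | intermediate
5 | N1,N12-bis(trifluoroacetyl)-N4,N9-bis(benzyloxycarbonyl)spermine | O=C(NCCCN(CCCCN(CCCNC(=O)C(F)(F)F)C(=O)OCc1ccccc1)C(=O)OCc1ccccc1)C(F)(F)F | intermediate
6 | N4,N9-bis(benzyloxycarbonyl)spermine | NCCCN(CCCCN(CCCN)C(=O)OCc1ccccc1)C(=O)OCc1ccccc1 | intermediate
7 | acryloyl chloride | C=CC(=O)Cl | starting material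
8 | dibenzyl butane-1,4-diylbis[(3-acrylamidopropyl)carbamate] | C=CC(=O)NCCCN(CCCCN(CCCNC(=O)C=C)C(=O)OCc1ccccc1)C(=O)OCc1ccccc1 | intermediate
9 | 4-bromocatechol | Oc1ccc(Br)cc1O | starting material
10 | benzyl bromide | BrCc1ccccc1 | starting material
11 | 4-bromo-1,2-bis(benzyloxy)benzene | Brc1ccc(OCc2ccccc2)c(OCc2ccccc2)c1 | intermediate
12 | N4,N9-bis(benzyloxycarbonyl)-N1,N12-bis[(E)-3,4-bis(benzyloxy)cinnamoyl]spermine | O=C(/C=C/c1ccc(OCc2ccccc2)c(OCc2ccccc2)c1)NCCCN(CCCCN(CCCNC(=O)/C=C/c1ccc(OCc2ccccc2)c(OCc2ccccc2)c1)C(=O)OCc1ccccc1)C(=O)OCc1ccccc1 | intermediate
13 | kukoamine A | O=C(CCc1ccc(O)c(O)c1)NCCCNCCCCNCCCNC(=O)CCc1ccc(O)c(O)c1 | target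

**Step count**

Total: 6 steps. Longest linear sequence: 5 steps (steps 1, 2, 3, 5, 6); step 4 is a one-step side branch.

**Steps most likely to fail, with fallbacks**

Step 5. The two-fold coupling may stall after the first arylation, or the bis-acrylamide may oligomerise thermally before slow oxidative addition into the electron-rich aryl bromide catches up. In that case the arylpropenoyl unit would be made away from the polyamine and without palladium. Knoevenagel–Doebner condensation of commercial 3,4-bis(benzyloxy)benzaldehyde with malonic acid (pyridine, piperidine, 90 °C) should give (E)-3-[3,4-bis(benzyloxy)phenyl]prop-2-enoic acid F1. The fallback sets out from diamine 6, which is acylated at both primary amines with F1 (EDC·HCl, HOBt, iPr2NEt, CH2Cl2), and it comes back to the route at 12.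

Step 1. The primary/secondary discrimination in the trifluoroacetylation may be lost (over-acylation or under-acylation), so that a statistical mixture is carried through the carbamate formation. The fallback sets out from spermine 1 and uses imide protection. N-Ethoxycarbonylphthalimide (2 equiv, CH2Cl2, rt) reacts only with primary amines and should give N1,N12-bis(phthaloyl)spermine F2. Carbamate formation with 3 and Et3N then gives N1,N12-bis(phthaloyl)-N4,N9-bis(benzyloxycarbonyl)spermine F3. Hydrazinolysis (N2H4·H2O, EtOH, reflux) frees the primary amines, and the fallback comes back to the route at 6.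

Step 3. Primary amine not yet acylated may add in conjugate fashion to acrylamide already formed, and the product may polymerise on concentration. The fallback sets out from 6 and masks the alkene during the acylation. 3-Chloropropanoyl chloride under two-phase conditions (aqueous NaHCO3, CH2Cl2, 0 °C) should give dibenzyl butane-1,4-diylbis{[3-(3-chloropropanamido)propyl]carbamate} F4. Once no free amine remains, elimination of HCl with excess Et3N (MeCN, 60 °C) unveils both acrylamides, and the fallback comes back to the route at 8.

**Further compounds**

F1 | step 5 | (E)-3-[3,4-bis(benzyloxy)phenyl]prop-2-enoic acid | O=C(O)/C=C/c1ccc(OCc2ccccc2)c(OCc2ccccc2)c1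
F2 | step 1 | N1,N12-bis(phthaloyl)spermine | O=C1c2ccccc2C(=O)N1CCCNCCCCNCCCN1C(=O)c2ccccc2C1=O
F3 | step 1 | N1,N12-bis(phthaloyl)-N4,N9-bis(benzyloxycarbonyl)spermine | O=C1c2ccccc2C(=O)N1CCCN(CCCCN(CCCN1C(=O)c2ccccc2C1=O)C(=O)OCc1ccccc1)C(=O)OCc1ccccc1
F4 | step 3 | dibenzyl butane-1,4-diylbis{[3-(3-chloropropanamido)propyl]carbamate} | ClCCC(=O)NCCCN(CCCCN(CCCNC(=O)CCCl)C(=O)OCc1ccccc1)C(=O)OCc1ccccc1
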